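**Retrosynthetic overview**

- Naamidine F ⇐ oxidation of the 2,5-dimethoxy pair of a 2,3,4,5-tetramethoxyphenyl ring with (NH4)2Ce(NO3)6 ⇐ condensation of the free 2-aminoimidazole with N-methylparabanic acid ⇐ removal of two Boc groups.
- 4,5-Dibenzyl-2-aminoimidazole skeleton ⇐ Negishi union of C4 of an imidazol-4-yl triflate with the benzylic carbon of 4-methoxybenzylzinc chloride.
- Imidazol-4-yl triflate ⇐ O-triflation of the C5 enolate of bis-Boc 5-(tetramethoxybenzyl)creatinine ⇐ creatinine + 2,3,4,5-tetramethoxybenzaldehyde (Knoevenagel, hydrogenation, Boc2O) ⇐ Rieche formylation of 1,2,3,4-tetramethoxybenzene.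
- Feature used: N1-methyl, C2–NH2, N3, C4 and C5 of the imidazole are the intact creatinine ring. Its C5 methylene takes the tetramethoxybenzyl arm, and its C4 lactam carbonyl becomes the leaving group on the carbon that must carry the 4-methoxybenzyl group.
- Ring order: no ring is built. The creatinine ring is aromatised at the triflation, the dehydrohydantoin ring arrives with N-methylparabanic acid, and the quinone ring is unmasked last from the benzene ring.

Key step: step 7

Assumption: the second Boc group is taken to go to the exocyclic nitrogen, as with 2-aminoazines; a regioisomer with one Boc on N3 would still enolise at C5, triflate on oxygen, couple and give the same free amine on acidolysis.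
Assumption: the arylidene intermediate is drawn as the E isomer (aryl away from the N-methyl group); either geometry serves because the alkene is hydrogenated. The target has no stereocentre, and the C5 stereocentre of the saturated lactams is racemic and becomes sp2 again at the triflation.

**Route**

Step 1
Reactants: 1 1,2,3,4-tetramethoxybenzene
Product: 2 2,3,4,5-tetramethoxybenzaldehyde
Conditions: Cl2CHOMe, TiCl4, CH2Cl2, −10 to 0 °C; then ice/aq. HCl
Reagents that add atoms: dichloromethyl methyl ether, COC(Cl)Cl; water (hydrolytic work-up), O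
Why: Rieche formylation, in which the TiCl4-activated dichloromethyl ether attacks the only kind of free ring position (C5 and C6 are equivalent, each ortho and para to methoxy groups) and hydrolysis of the α-chloro ether gives the aldehyde.

Step 2
Reactants: 2 2,3,4,5-tetramethoxybenzaldehyde; 3 creatinine
Product: 4 (5E)-2-amino-1-methyl-5-(2,3,4,5-tetramethoxybenzylidene)-1,5-dihydro-4H-imidazol-4-one
Conditions: NaOAc, AcOH, 115 °C
Reagents that add atoms: none
Why: Knoevenagel (aldol) condensation at the C5 active methylene of creatinine, a long-established reaction of creatinine with aromatic aldehydes in buffered acetic acid; the alkene geometry is not controlled and need not be.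

Step 3
Reactants: 4 (5E)-2-amino-1-methyl-5-(2,3,4,5-tetramethoxybenzylidene)-1,5-dihydro-4H-imidazol-4-one
Product: 5 (±)-2-amino-1-methyl-5-(2,3,4,5-tetramethoxybenzyl)-1,5-dihydro-4H-imidazol-4-one
Conditions: H2 (3 atm), 10% Pd/C, MeOH/AcOH (10:1), 25 °C
Reagents that add atoms: none
Why: Heterogeneous catalytic hydrogenation of the conjugated exocyclic alkene, which leaves the aryl methyl ethers and the cyclic acylguanidine untouched; the new C5 stereocentre forms as a racemate and is erased in step 5.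

Step 4
Reactants: 5 (±)-2-amino-1-methyl-5-(2,3,4,5-tetramethoxybenzyl)-1,5-dihydro-4H-imidazol-4-one
Product: 6 (±)-di-tert-butyl [1-methyl-4-oxo-5-(2,3,4,5-tetramethoxybenzyl)-4,5-dihydro-1H-imidazol-2-yl]imidodicarbonate
Conditions: Boc2O (2.3 equiv), DMAP (0.1 equiv), MeCN, 25 °C
Reagents that add atoms: di-tert-butyl dicarbonate, CC(C)(C)OC(=O)OC(=O)OC(C)(C)C
Why: DMAP-catalysed exhaustive Boc protection of the exocyclic acylguanidine nitrogen removes every N–H so that C5–H is the only acidic site left, and the reagent is held just above two equivalents so that the C5 enol is not carbonated.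

Step 5
Reactants: 6 (±)-di-tert-butyl [1-methyl-4-oxo-5-(2,3,4,5-tetramethoxybenzyl)-4,5-dihydro-1H-imidazol-2-yl]imidodicarbonate
Product: 8 2-[bis(tert-butoxycarbonyl)amino]-1-methyl-5-(2,3,4,5-tetramethoxybenzyl)-1H-imidazol-4-yl trifluoromethanesulfonate, via potassium imidazol-4-olate 7 (not isolated)
Conditions: KN(SiMe3)2 (1.1 equiv), THF, −78 °C; then PhNTf2 (1.2 equiv), −78 to 0 °C
Reagents that add atoms: N-phenylbis(trifluoromethanesulfonimide), O=S(=O)(N(c1ccccc1)S(=O)(=O)C(F)(F)F)C(F)(F)F
Why: Proposed new method: KN(SiMe3)2 removes the C5–H (α to the lactam carbonyl and bound to N1) to give olate 7, whose ring is a 6π aromatic imidazole, and the hard oxygen terminus of this ambident anion attacks sulfur of PhNTf2 because only O-sulfonylation keeps the aromatic ring while N3 is shielded by the imidodicarbonate and C5 is fully substituted; the closest known reaction type is O-triflation of lactam enolates that aromatise (oxazol-4(5H)-ones, thiazol-4(5H)-ones, pyridones) to heteroaryl triflates.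

Step 6
Reactants: 9 4-methoxybenzyl chloride
Product: 10 4-methoxybenzylzinc chloride (titrated THF solution containing LiCl, used directly)
Conditions: Zn dust, LiCl, BrCH2CH2Br (cat.), Me3SiCl (cat.), THF, 25 °C
Reagents that add atoms: zinc, [Zn]
Why: LiCl-promoted direct insertion of zinc into a benzylic chloride is a standard preparation of benzylic zinc chlorides, and the chloride leaving group and mild temperature keep Wurtz coupling low.

Step 7
Reactants: 8 2-[bis(tert-butoxycarbonyl)amino]-1-methyl-5-(2,3,4,5-tetramethoxybenzyl)-1H-imidazol-4-yl trifluoromethanesulfonate; 10 4-methoxybenzylzinc chloride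
Product: 11 di-tert-butyl [4-(4-methoxybenzyl)-1-methyl-5-(2,3,4,5-tetramethoxybenzyl)-1H-imidazol-2-yl]imidodicarbonate
Conditions: Pd(PPh3)4 (5 mol %), 10 (1.6 equiv, LiCl carried over from step 6), THF, 60 °C
Reagents that add atoms: none
Why: Proposed new method: zerovalent palladium, helped by the chloride carried over with the zinc reagent, inserts into the C4–O bond of triflate 8 to give a divalent imidazol-4-ylpalladium species, the 4-methoxybenzyl group is transferred from zinc, and reductive elimination forms the C4–CH2 bond and returns zerovalent palladium. The closest known reaction type is the Negishi coupling of aryl and heteroaryl triflates (pyridyl, quinolyl, oxazol-4-yl) with benzylic zinc halides; the new element is a 2-aminoimidazol-4-yl triflate as the electrophile. No ring is closed and no stereocentre is formed; the step joins C4 of the creatinine-derived ring to the benzylic carbon and completes the 4,5-dibenzyl-2-aminoimidazole skeleton. The selectivity needed is insertion into C–O instead of attack of the organometallic at sulfur, which would return the lactam; the soft, weakly nucleophilic zinc reagent and the two electron-withdrawing carbamates on the C2 nitrogen, which lower the electron density of the ring, should secure it. The benzyl group on palladium has no β-hydrogen on an sp3 carbon, so β-hydride elimination cannot compete, and the absence of any N–H in 8 prevents protonolysis of the zinc reagent and binding of a free amino group to palladium.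

Step 8
Reactants: 11 di-tert-butyl [4-(4-methoxybenzyl)-1-methyl-5-(2,3,4,5-tetramethoxybenzyl)-1H-imidazol-2-yl]imidodicarbonate
Product: 12 4-(4-methoxybenzyl)-1-methyl-5-(2,3,4,5-tetramethoxybenzyl)-1H-imidazol-2-amine
Conditions: CF3CO2H/CH2Cl2 (1:4), 0 to 25 °C; then aq. NaHCO3
Reagents that add atoms: none
Why: Acidolytic Boc removal by loss of tert-butyl cation and decarboxylation, to which the aryl methyl ethers and the benzylic C–C bonds are inert.

Step 9
Reactants: 12 4-(4-methoxybenzyl)-1-methyl-5-(2,3,4,5-tetramethoxybenzyl)-1H-imidazol-2-amine; 13 1-methylimidazolidine-2,4,5-trione (N-methylparabanic acid)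
Product: 15 5-{[4-(4-methoxybenzyl)-1-methyl-5-(2,3,4,5-tetramethoxybenzyl)-1H-imidazol-2-yl]amino}-3-methyl-4H-imidazole-2,4(3H)-dione, via O-silyl imidate of N-methylparabanic acid 14 (not isolated)
Conditions: 13, N,O-bis(trimethylsilyl)acetamide, MeCN, 25 °C; then 12, PhMe, 110 °C
Reagents that add atoms: none
Why: Silylation of the imide N–H of 13 gives imidate 14, whose C4 undergoes addition–elimination with the exocyclic amine of 12 (amidine formation), the established way to attach this dehydrohydantoin to 2-amino-1-methylimidazoles; C4 reacts, not C5, because only the carbonyl next to the unsubstituted nitrogen can be activated as an imidate.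

Step 10
Reactants: 15 5-{[4-(4-methoxybenzyl)-1-methyl-5-(2,3,4,5-tetramethoxybenzyl)-1H-imidazol-2-yl]amino}-3-methyl-4H-imidazole-2,4(3H)-dione
Product: 16 naamidine F, 5-{[5-[(4,5-dimethoxy-3,6-dioxocyclohexa-1,4-dien-1-yl)methyl]-4-(4-methoxybenzyl)-1-methyl-1H-imidazol-2-yl]amino}-3-methyl-4H-imidazole-2,4(3H)-dione
Conditions: (NH4)2Ce(NO3)6 (2.5 equiv), MeCN/H2O (2:1), 0 °C
Reagents that add atoms: water, O
Why: Oxidative demethylation of the para-dimethoxy pair by single-electron oxidation with tetravalent cerium, as in the preparation of 2,3-dimethoxy-5-alkylbenzoquinones from 2,3,4,5-tetramethoxyalkylbenzenes; the tetramethoxyphenyl ring is far more electron-rich than the anisyl ring, and the imidazole is protonated in the acidic medium with its amino group tied up in the acylamidine.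

**Compound list**

1 | 1,2,3,4-tetramethoxybenzene | COc1ccc(OC)c(OC)c1OC | starting material
2 | 2,3,4,5-tetramethoxybenzaldehyde | O=Cc1cc(OC)c(OC)c(OC)c1OC | intermediate
3 | creatinine | CN1CC(=O)N=C1N | starting material
4 | (5E)-2-amino-1-methyl-5-(2,3,4,5-tetramethoxybenzylidene)-1,5-dihydro-4H-imidazol-4-one | CN1C(N)=NC(=O)/C1=C\c1cc(OC)c(OC)c(OC)c1OC | intermediate
5 | (±)-2-amino-1-methyl-5-(2,3,4,5-tetramethoxybenzyl)-1,5-dihydro-4H-imidazol-4-one | CN1C(N)=NC(=O)C1Cc1cc(OC)c(OC)c(OC)c1OC | intermediate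
6 | (±)-di-tert-butyl [1-methyl-4-oxo-5-(2,3,4,5-tetramethoxybenzyl)-4,5-dihydro-1H-imidazol-2-yl]imidodicarbonate | CN1C(N(C(=O)OC(C)(C)C)C(=O)OC(C)(C)C)=NC(=O)C1Cc1cc(OC)c(OC)c(OC)c1OC | intermediate
7 | potassium 2-[bis(tert-butoxycarbonyl)amino]-1-methyl-5-(2,3,4,5-tetramethoxybenzyl)-1H-imidazol-4-olate | Cn1c(N(C(=O)OC(C)(C)C)C(=O)OC(C)(C)C)nc([O-])c1Cc1cc(OC)c(OC)c(OC)c1OC.[K+] | intermediate (not isolated)
8 | 2-[bis(tert-butoxycarbonyl)amino]-1-methyl-5-(2,3,4,5-tetramethoxybenzyl)-1H-imidazol-4-yl trifluoromethanesulfonate | Cn1c(N(C(=O)OC(C)(C)C)C(=O)OC(C)(C)C)nc(OS(=O)(=O)C(F)(F)F)c1Cc1cc(OC)c(OC)c(OC)c1OC | intermediate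
9 | 4-methoxybenzyl chloride | COc1ccc(CCl)cc1 | starting material
10 | 4-methoxybenzylzinc chloride | COc1ccc(C[Zn]Cl)cc1 | intermediate
11 | di-tert-butyl [4-(4-methoxybenzyl)-1-methyl-5-(2,3,4,5-tetramethoxybenzyl)-1H-imidazol-2-yl]imidodicarbonate | Cn1c(N(C(=O)OC(C)(C)C)C(=O)OC(C)(C)C)nc(Cc2ccc(OC)cc2)c1Cc1cc(OC)c(OC)c(OC)c1OC | intermediate
12 | 4-(4-methoxybenzyl)-1-methyl-5-(2,3,4,5-tetramethoxybenzyl)-1H-imidazol-2-amine | Cn1c(N)nc(Cc2ccc(OC)cc2)c1Cc1cc(OC)c(OC)c(OC)c1OC | intermediate
13 | 1-methylimidazolidine-2,4,5-trione (N-methylparabanic acid) | CN1C(=O)NC(=O)C1=O | starting material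
14 | 1-methyl-4-(trimethylsilyloxy)-1H-imidazole-2,5-dione | CN1C(=O)N=C(O[Si](C)(C)C)C1=O | intermediate (not isolated)
15 | 5-{[4-(4-methoxybenzyl)-1-methyl-5-(2,3,4,5-tetramethoxybenzyl)-1H-imidazol-2-yl]amino}-3-methyl-4H-imidazole-2,4(3H)-dione | COc1cc(Cc2c(Cc3ccc(OC)cc3)nc(NC3=NC(=O)N(C)C3=O)n2C)c(OC)c(OC)c1OC | intermediate
16 | naamidine F | COC1=C(OC)C(=O)C(Cc2c(Cc3ccc(OC)cc3)nc(NC3=NC(=O)N(C)C3=O)n2C)=CC1=O | target

**Step count**

Total step count: 10. Longest linear sequence: 9 steps (steps 1–5 and 7–10, from 1 to 16); step 6 is a one-step branch.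

**Steps most likely to fail**

1. Step 5 (proposed new method). The ambident olate may be sulfonylated at N3 or C5 instead of oxygen, or the electron-rich triflate may lose its sulfonyl group by S–O hydrolysis during isolation. The fallback uses known chemistry, sets out from aldehyde 2 and comes back at amine 12. Commercial 4,5-diiodo-1-methylimidazole undergoes selective iodine–magnesium exchange at C5 with EtMgBr (THF, 0 °C) to give (4-iodo-1-methyl-1H-imidazol-5-yl)magnesium bromide F1, which adds to 2 to give (±)-(4-iodo-1-methyl-1H-imidazol-5-yl)(2,3,4,5-tetramethoxyphenyl)methanol F2. Ionic deoxygenation (Et3SiH, CF3CO2H, CH2Cl2) should give 4-iodo-1-methyl-5-(2,3,4,5-tetramethoxybenzyl)-1H-imidazole F3. Negishi coupling of this iodoimidazole with zinc reagent 10 (Pd(PPh3)4, THF, 60 °C) should give 4-(4-methoxybenzyl)-1-methyl-5-(2,3,4,5-tetramethoxybenzyl)-1H-imidazole F4. Lithiation at C2 (n-BuLi, THF, −78 °C) gives [4-(4-methoxybenzyl)-1-methyl-5-(2,3,4,5-tetramethoxybenzyl)-1H-imidazol-2-yl]lithium F5, which is quenched with tosyl azide to give 2-azido-4-(4-methoxybenzyl)-1-methyl-5-(2,3,4,5-tetramethoxybenzyl)-1H-imidazole F6. Hydrogenation (H2, Pd/C, EtOH) should then give 12.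

2. Step 7 (proposed new method). Oxidative addition into the electron-rich C4–O bond may be slow, so that attack of the zinc reagent at sulfur (return to the lactam), homocoupling of the benzylzinc reagent, or zinc-chloride-induced loss of a Boc group takes over. The fallback uses known chemistry, sets out from lactam 5 and comes back at amine 12. Hydrolysis of the cyclic acylguanidine with Ba(OH)2 (H2O, 120 °C, then removal of barium with CO2) should give (±)-N-methyl-3-(2,3,4,5-tetramethoxyphenyl)alanine F7. Boc2O/NaOH (dioxane/H2O) gives (±)-N-(tert-butoxycarbonyl)-N-methyl-3-(2,3,4,5-tetramethoxyphenyl)alanine F8. Coupling with MeNH(OMe)·HCl (EDC·HCl, HOBt, iPr2NEt, CH2Cl2) gives the Weinreb amide (±)-tert-butyl {1-[methoxy(methyl)amino]-1-oxo-3-(2,3,4,5-tetramethoxyphenyl)propan-2-yl}(methyl)carbamate F9. Commercial 4-methoxybenzylmagnesium chloride (THF, 0 °C) gives the ketone (±)-tert-butyl [4-(4-methoxyphenyl)-3-oxo-1-(2,3,4,5-tetramethoxyphenyl)butan-2-yl](methyl)carbamate F10. HCl in dioxane gives (±)-1-(4-methoxyphenyl)-3-(methylamino)-4-(2,3,4,5-tetramethoxyphenyl)butan-2-one hydrochloride F11. Condensation of this α-amino ketone with cyanamide (EtOH/H2O, pH 4–5, 95 °C; then NaOH) closes the 2-aminoimidazole with the N-methyl nitrogen next to the tetramethoxybenzyl-bearing carbon and gives 12.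

3. Step 4. The second acylation may go to N3 or to the C5 enol oxygen, or stall at the mono-carbamate, leaving an N–H that consumes base and opens an N-sulfonylation path in step 5. The fallback sets out from lactam 5 and comes back at amine 12, replacing the two carbamates by one amidine that cannot add twice and leaves no N–H. Me2NCH(OMe)2 (PhMe, 80 °C) should give (±)-N'-[1-methyl-4-oxo-5-(2,3,4,5-tetramethoxybenzyl)-4,5-dihydro-1H-imidazol-2-yl]-N,N-dimethylformimidamide F12. KN(SiMe3)2 (THF, −78 °C) gives potassium 2-{[(E)-(dimethylamino)methylidene]amino}-1-methyl-5-(2,3,4,5-tetramethoxybenzyl)-1H-imidazol-4-olate F13, and PhNTf2 gives 2-{[(E)-(dimethylamino)methylidene]amino}-1-methyl-5-(2,3,4,5-tetramethoxybenzyl)-1H-imidazol-4-yl trifluoromethanesulfonate F14. Coupling with 10 (Pd(PPh3)4, THF, 60 °C) gives N'-[4-(4-methoxybenzyl)-1-methyl-5-(2,3,4,5-tetramethoxybenzyl)-1H-imidazol-2-yl]-N,N-dimethylformimidamide F15. Hydrolysis of the amidine (aq. HCl, EtOH, 60 °C; then NaHCO3) gives 12.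

**Further compounds**

F1 | step 5 | (4-iodo-1-methyl-1H-imidazol-5-yl)magnesium bromide | Cn1cnc(I)c1[Mg]Br
F2 | step 5 | (±)-(4-iodo-1-methyl-1H-imidazol-5-yl)(2,3,4,5-tetramethoxyphenyl)methanol | Cn1cnc(I)c1C(O)c1cc(OC)c(OC)c(OC)c1OC
F3 | step 5 | 4-iodo-1-methyl-5-(2,3,4,5-tetramethoxybenzyl)-1H-imidazole | Cn1cnc(I)c1Cc1cc(OC)c(OC)c(OC)c1OC
F4 | step 5 | 4-(4-methoxybenzyl)-1-methyl-5-(2,3,4,5-tetramethoxybenzyl)-1H-imidazole | Cn1cnc(Cc2ccc(OC)cc2)c1Cc1cc(OC)c(OC)c(OC)c1OC
F5 | step 5 | [4-(4-methoxybenzyl)-1-methyl-5-(2,3,4,5-tetramethoxybenzyl)-1H-imidazol-2-yl]lithium | [Li]c1nc(Cc2ccc(OC)cc2)c(Cc2cc(OC)c(OC)c(OC)c2OC)n1C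
F6 | step 5 | 2-azido-4-(4-methoxybenzyl)-1-methyl-5-(2,3,4,5-tetramethoxybenzyl)-1H-imidazole | Cn1c(N=[N+]=[N-])nc(Cc2ccc(OC)cc2)c1Cc1cc(OC)c(OC)c(OC)c1OC
F7 | step 7 | (±)-N-methyl-3-(2,3,4,5-tetramethoxyphenyl)alanine | CNC(Cc1cc(OC)c(OC)c(OC)c1OC)C(=O)O
F8 | step 7 | (±)-N-(tert-butoxycarbonyl)-N-methyl-3-(2,3,4,5-tetramethoxyphenyl)alanine | CN(C(=O)OC(C)(C)C)C(Cc1cc(OC)c(OC)c(OC)c1OC)C(=O)O
F9 | step 7 | (±)-tert-butyl {1-[methoxy(methyl)amino]-1-oxo-3-(2,3,4,5-tetramethoxyphenyl)propan-2-yl}(methyl)carbamate | CON(C)C(=O)C(Cc1cc(OC)c(OC)c(OC)c1OC)N(C)C(=O)OC(C)(C)C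
F10 | step 7 | (±)-tert-butyl [4-(4-methoxyphenyl)-3-oxo-1-(2,3,4,5-tetramethoxyphenyl)butan-2-yl](methyl)carbamate | COc1ccc(CC(=O)C(Cc2cc(OC)c(OC)c(OC)c2OC)N(C)C(=O)OC(C)(C)C)cc1
F11 | step 7 | (±)-1-(4-methoxyphenyl)-3-(methylamino)-4-(2,3,4,5-tetramethoxyphenyl)butan-2-one hydrochloride | CNC(Cc1cc(OC)c(OC)c(OC)c1OC)C(=O)Cc1ccc(OC)cc1.Cl
F12 | step 4 | (±)-N'-[1-methyl-4-oxo-5-(2,3,4,5-tetramethoxybenzyl)-4,5-dihydro-1H-imidazol-2-yl]-N,N-dimethylformimidamide | CN(C)/C=N/C1=NC(=O)C(Cc2cc(OC)c(OC)c(OC)c2OC)N1C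
F13 | step 4 | potassium 2-{[(E)-(dimethylamino)methylidene]amino}-1-methyl-5-(2,3,4,5-tetramethoxybenzyl)-1H-imidazol-4-olate | CN(C)/C=N/c1nc([O-])c(Cc2cc(OC)c(OC)c(OC)c2OC)n1C.[K+]
F14 | step 4 | 2-{[(E)-(dimethylamino)methylidene]amino}-1-methyl-5-(2,3,4,5-tetramethoxybenzyl)-1H-imidazol-4-yl trifluoromethanesulfonate | CN(C)/C=N/c1nc(OS(=O)(=O)C(F)(F)F)c(Cc2cc(OC)c(OC)c(OC)c2OC)n1C
F15 | step 4 | N'-[4-(4-methoxybenzyl)-1-methyl-5-(2,3,4,5-tetramethoxybenzyl)-1H-imidazol-2-yl]-N,N-dimethylformimidamide | CN(C)/C=N/c1nc(Cc2ccc(OC)cc2)c(Cc2cc(OC)c(OC)c(OC)c2OC)n1C
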